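**Retrosynthetic overview**
1. Target 10 comes from allylquinone 9 by cross-metathesis (allyl to prenyl), and 9 from bromoquinone 8 by Stille allylation of the C–Br bond.
2. 8 comes from the symmetric dibromide 6 by mono-hydrolysis of one C–Br (to 7) and O-methylation.
3. 6 comes from 2,5-dibromo-1,4-benzoquinone and two molecules of indole by two acid-promoted Michael additions of indole C-3 to the quinone, each followed by re-oxidation; these are the key fragment-joining C–C bonds.
4. No ring is formed: both indole bicycles and the six-membered quinone ring are bought intact. The order of attachment is first indole, second indole, oxygen substituent, carbon side chain.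

Assumption: the target has no stereocentre and no stereogenic alkene (the prenyl alkene carries two identical methyls), so it is one achiral compound and the route needs no stereocontrol.

**Route**

Step 1
Reactants: 1 indole; 2 2,5-dibromo-1,4-benzoquinone
Product: 4 2,5-dibromo-3-(1H-indol-3-yl)-1,4-benzoquinone, via indolyl-dibromohydroquinone 3 (not isolated)
Conditions: conc. H2SO4, THF, rt, 16 h (2 in slight excess); then DDQ (1.1 equiv), rt
Reagents that add atoms: none
Why: Acid-promoted Michael (conjugate Friedel–Crafts) addition of the enamine-like indole C-3 to an unsubstituted enone carbon of the bromine-activated quinone gives hydroquinone 3 after tautomerisation, and DDQ dehydrogenates it back to the quinone; no stereocentre is formed.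

Step 2
Reactants: 4 2,5-dibromo-3-(1H-indol-3-yl)-1,4-benzoquinone; 1 indole
Product: 6 2,5-dibromo-3,6-di(1H-indol-3-yl)-1,4-benzoquinone, via bis(indolyl)dibromohydroquinone 5 (not isolated)
Conditions: indole (1.5 equiv, slow addition), conc. H2SO4, THF, rt to 40 °C; then DDQ (1.1 equiv), rt
Reagents that add atoms: none
Why: Second acid-promoted Michael addition, in which the only remaining C–H enone carbon of 4 (para to the first indolyl) is the one position that can re-aromatise by tautomerisation, so the 3,6-bis(indolyl) pattern is fixed before DDQ re-oxidation; no stereocentre is formed.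

Step 3
Reactants: 6 2,5-dibromo-3,6-di(1H-indol-3-yl)-1,4-benzoquinone
Product: 7 2-bromo-5-hydroxy-3,6-di(1H-indol-3-yl)-1,4-benzoquinone
Conditions: 1 M aq. NaOH (3 equiv), THF, 0 °C to rt, monitored; then 1 M HCl to pH 2–3; product taken into aq. NaHCO3 and re-acidified
Reagents that add atoms: sodium hydroxide, [Na+].[OH-]
Why: Addition–elimination (vinylogous acyl substitution) of hydroxide at one C–Br gives a hydroxyquinone that is ionised at once to a vinylogous carboxylate, which shuts down attack at the second C–Br under mild conditions (as in chloranil to trichlorohydroxyquinone); no stereocentre is formed.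

Step 4
Reactants: 7 2-bromo-5-hydroxy-3,6-di(1H-indol-3-yl)-1,4-benzoquinone
Product: 8 2-bromo-3,6-di(1H-indol-3-yl)-5-methoxy-1,4-benzoquinone
Conditions: Me3SiCHN2 (2 M in hexanes, 1.3 equiv), CH2Cl2/MeOH 5:1, 0 °C
Reagents that add atoms: trimethylsilyldiazomethane, C[Si](C)(C)C=[N+]=[N-]
Why: O-Methylation of a vinylogous carboxylic acid (pKa about 4) by a diazoalkane, in which the acid protonates the reagent and the ion pair collapses to the methyl ether while the much less acidic indole N–H groups and the fully substituted quinone are left alone; no stereocentre is formed.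

Step 5
Reactants: 8 2-bromo-3,6-di(1H-indol-3-yl)-5-methoxy-1,4-benzoquinone
Product: 9 2-allyl-3,6-di(1H-indol-3-yl)-5-methoxy-1,4-benzoquinone
Conditions: allylSnBu3 (1.5 equiv), Pd(PPh3)4 (5 mol %), CuBr (10 mol %), 1,4-dioxane, 90 °C, argon; aq. KF work-up
Reagents that add atoms: allyltributylstannane, C=CC[Sn](CCCC)(CCCC)CCCC
Why: Stille cross-coupling, in which the bromoquinone acts as a vinylogous acyl bromide that adds readily to zerovalent palladium, the unsubstituted allyl group transfers from tin without regiochemical ambiguity, and the neutral conditions spare the quinone, the enol ether and the free N–H groups; no stereocentre is formed.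

Step 6
Reactants: 9 2-allyl-3,6-di(1H-indol-3-yl)-5-methoxy-1,4-benzoquinone
Product: 10 2,5-di(1H-indol-3-yl)-3-methoxy-6-(3-methylbut-2-en-1-yl)-1,4-benzoquinone
Conditions: 2-methylbut-2-ene (large excess, co-solvent), second-generation Grubbs catalyst RuCl2(=CHPh)(PCy3)(H2IMes) (5 mol %), CH2Cl2, 40 °C, sealed tube
Reagents that add atoms: 2-methylbut-2-ene, CC=C(C)C
Why: Olefin cross-metathesis of the terminal alkene with excess 2-methylbut-2-ene converts allyl into prenyl with loss of propene, the trisubstituted product is inert to further metathesis, quinones are tolerated by the ruthenium carbene, and the two alkene methyls are identical so no alkene geometry or stereocentre arises.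

**Compound list**
1 | indole (1H-indole) | c1ccc2[nH]ccc2c1 | starting material
2 | 2,5-dibromo-1,4-benzoquinone | O=C1C=C(Br)C(=O)C=C1Br | starting material
3 | 2,5-dibromo-3-(1H-indol-3-yl)benzene-1,4-diol (hydroquinone adduct, not isolated) | Oc1cc(Br)c(O)c(-c2c[nH]c3ccccc23)c1Br | intermediate
4 | 2,5-dibromo-3-(1H-indol-3-yl)-1,4-benzoquinone | O=C1C=C(Br)C(=O)C(c2c[nH]c3ccccc23)=C1Br | intermediate
5 | 2,5-dibromo-3,6-di(1H-indol-3-yl)benzene-1,4-diol (hydroquinone adduct, not isolated) | Oc1c(Br)c(-c2c[nH]c3ccccc23)c(O)c(Br)c1-c1c[nH]c2ccccc12 | intermediate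
6 | 2,5-dibromo-3,6-di(1H-indol-3-yl)-1,4-benzoquinone | O=C1C(Br)=C(c2c[nH]c3ccccc23)C(=O)C(Br)=C1c1c[nH]c2ccccc12 | intermediate
7 | 2-bromo-5-hydroxy-3,6-di(1H-indol-3-yl)-1,4-benzoquinone | O=C1C(Br)=C(c2c[nH]c3ccccc23)C(=O)C(O)=C1c1c[nH]c2ccccc12 | intermediate
8 | 2-bromo-3,6-di(1H-indol-3-yl)-5-methoxy-1,4-benzoquinone | COC1=C(c2c[nH]c3ccccc23)C(=O)C(Br)=C(c2c[nH]c3ccccc23)C1=O | intermediate
9 | 2-allyl-3,6-di(1H-indol-3-yl)-5-methoxy-1,4-benzoquinone | COC1=C(c2c[nH]c3ccccc23)C(=O)C(CC=C)=C(c2c[nH]c3ccccc23)C1=O | intermediate
10 | 2,5-di(1H-indol-3-yl)-3-methoxy-6-(3-methylbut-2-en-1-yl)-1,4-benzoquinone (CNP0506434.0, achiral) | COC1=C(c2c[nH]c3ccccc23)C(=O)C(CC=C(C)C)=C(c2c[nH]c3ccccc23)C1=O | target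

**Totals**
Total step count: 6. Longest linear sequence: 6 steps (2 to 10).

**Steps most likely to fail, with fallbacks**

Step 5 (Stille allylation of a hindered, donor-substituted bromoquinone). The fallback sets out from 8 and comes back to the route at 10, and it needs no palladium–quinone bond. Hydrogenation of 8 (H2, Pd/C, Et3N, EtOAc/MeOH) first reduces the quinone to 2-bromo-3,6-di(1H-indol-3-yl)-5-methoxybenzene-1,4-diol F1 and then hydrogenolyses its C–Br bond to 2,5-di(1H-indol-3-yl)-3-methoxybenzene-1,4-diol F2. Ag2O in THF re-oxidises this to 2,5-di(1H-indol-3-yl)-3-methoxy-1,4-benzoquinone F3, which has one free ring C–H. Tributyl(3-methylbut-2-en-1-yl)stannane and BF3·OEt2 in CH2Cl2 at −78 °C then prenylate it by carbonyl allylation. Attack through the γ-carbon of the stannane at the C-4 carbonyl gives the quinol 4-hydroxy-2,5-di(1H-indol-3-yl)-3-methoxy-4-(2-methylbut-3-en-2-yl)cyclohexa-2,5-dien-1-one F4 (racemic, transient). A [3,3] shift moves the side chain to C-6 with a second allylic inversion, and tautomerisation gives 2,5-di(1H-indol-3-yl)-3-methoxy-6-(3-methylbut-2-en-1-yl)benzene-1,4-diol F5, as in the prenylation of 2,3-dimethoxy-5-methylbenzoquinone. Ag2O oxidation of this hydroquinone gives 10.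

Step 3 (stopping the hydrolysis at one C–Br). The fallback sets out from 6 and comes back to the route at 8, skipping 7. Instead of hydroxide then methylation, 6 is treated with NaOMe in THF/MeOH at −20 °C for a direct addition–elimination under kinetic control. The reaction is stopped at partial conversion, and 8 is separated by chromatography from recovered 6 (recycled) and from the dimethoxy over-reaction product. This fallback makes no new compound (F0).

Step 6 (cross-metathesis on a quinone that carries two free indoles, with possible allyl-to-propenyl isomerisation). The fallback sets out from 8 and comes back to the route at 10, skipping 9. The prenyl group is brought in whole by Stille coupling of 8 with tributyl(3-methylbut-2-en-1-yl)stannane (Pd(PPh3)4, CuBr, DMF, 80 °C). Coupling occurs mainly at the unsubstituted α-terminus, and any 1,1-dimethylallyl isomer is removed by chromatography. This fallback makes no new compound (F0).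

**Further compounds**
F1 | step 5 | 2-bromo-3,6-di(1H-indol-3-yl)-5-methoxybenzene-1,4-diol | COc1c(O)c(-c2c[nH]c3ccccc23)c(Br)c(O)c1-c1c[nH]c2ccccc12
F2 | step 5 | 2,5-di(1H-indol-3-yl)-3-methoxybenzene-1,4-diol | COc1c(O)c(-c2c[nH]c3ccccc23)cc(O)c1-c1c[nH]c2ccccc12
F3 | step 5 | 2,5-di(1H-indol-3-yl)-3-methoxy-1,4-benzoquinone | COC1=C(c2c[nH]c3ccccc23)C(=O)C=C(c2c[nH]c3ccccc23)C1=O
F4 | step 5 | 4-hydroxy-2,5-di(1H-indol-3-yl)-3-methoxy-4-(2-methylbut-3-en-2-yl)cyclohexa-2,5-dien-1-one (racemic) | COC1=C(c2c[nH]c3ccccc23)C(=O)C=C(c2c[nH]c3ccccc23)C1(O)C(C)(C)C=C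
F5 | step 5 | 2,5-di(1H-indol-3-yl)-3-methoxy-6-(3-methylbut-2-en-1-yl)benzene-1,4-diol | COc1c(O)c(-c2c[nH]c3ccccc23)c(CC=C(C)C)c(O)c1-c1c[nH]c2ccccc12
F0 | step 3 | none | none
F0 | step 6 | none | none
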